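**Retrosynthetic overview**

1. Feature: the target is the C40 lycopene skeleton (C1 to C1') with an (E)-4-hydroxy-3-methylbut-2-enyl arm on C2 and on C2' and both ends closed to 2,6,6-trimethylcyclohexene rings (ring A = C1–C6, ring B = C1'–C6'), so forty of its fifty carbons can be bought as lycopene.
2. Last disconnection: ring A and ring B are opened at C1–C6 and C1'–C6' (retro cation–olefin cyclisation) to the acyclic C50 diol flavuxanthin, which carries isopropenyl groups on C2 and C2'.
3. Key disconnection: C2–C1'' and C2'–C1''' are cut, which leads to lycopene and two molecules of (E)-4-hydroxy-3-methylbut-2-enyl diphosphate (HMBPP); forward, a lycopene elongase transfers both arms and sets C2 and C2'.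
4. HMBPP is traced to (E)-4-chloro-2-methylbut-2-en-1-ol and diphosphate, and the chloro alcohol to 2-methyl-2-vinyloxirane.
5. Ring order: no ring exists before the last step; ring A and ring B are then closed one after the other by one C50 carotenoid β-cyclase.

Key step: step 3

Assumption: the lycopene elongase takes (E)-HMBPP itself as its C5 donor, so each hydroxyl enters with the donor and no later C–H oxidation is needed; this has not been shown with the isolated enzyme, although such enzymes deliver the hydroxylated product in hosts whose isoprenoid pathway contains HMBPP.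

**Route**

Step 1
Reactants: 1 2-methyl-2-vinyloxirane (isoprene monoxide, racemic)
Product: 3 (E)-4-chloro-2-methylbut-2-en-1-ol, via trichlorotitanium alkoxide 2 (not isolated)
Conditions: TiCl4 (1.5 equiv), CH2Cl2, −90 to −80 °C; then cold 1 M HCl
Reagents that add atoms: titanium tetrachloride, Cl[Ti](Cl)(Cl)Cl
Why: Lewis-acid-promoted SN2' opening of a vinyl epoxide, in which TiCl4 binds the oxirane oxygen, the tertiary allylic C–O bond breaks and chloride adds to the vinyl terminus, and the bulky titanated CH2O group should sit trans to the new CH2Cl so that the E alkene forms; the stereocentre of racemic 1 is lost.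

Step 2
Reactants: 3 (E)-4-chloro-2-methylbut-2-en-1-ol
Product: 4 (E)-4-hydroxy-3-methylbut-2-en-1-yl diphosphate (HMBPP; isolated as the triammonium salt, drawn as the free acid)
Conditions: (n-Bu4N)3HP2O7 (1.5 equiv), MeCN, 0 °C to rt; sulfonic acid cation-exchange resin (ammonium form), then cellulose chromatography (i-PrOH/MeCN/0.1 M NH4HCO3), lyophilisation
Reagents that add atoms: tris(tetra-n-butylammonium) hydrogen diphosphate, CCCC[N+](CCCC)(CCCC)CCCC.CCCC[N+](CCCC)(CCCC)CCCC.CCCC[N+](CCCC)(CCCC)CCCC.OP(=O)([O-])OP(=O)([O-])[O-]
Why: SN2 displacement of a primary allylic chloride by the diphosphate anion in a dipolar aprotic solvent, the standard preparation of allylic diphosphates from halides; the free primary hydroxyl is a much weaker nucleophile than diphosphate and the E alkene is not touched.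

Step 3
Reactants: 4 HMBPP (two equivalents consumed, used in excess); 5 all-E-lycopene
Product: 7 flavuxanthin, (2R,2'R)-2,2'-bis[(2E)-4-hydroxy-3-methylbut-2-enyl]-1,16,1',16'-tetradehydro-1,2,1',2'-tetrahydro-ψ,ψ-carotene, via nonaflavuxanthin 6 (not isolated)
Conditions: lycopene elongase, chosen from a panel for the (2R,2'R) product, as washed membrane fraction of recombinant Escherichia coli, 5 in phosphatidylcholine liposomes, 4 (about 6 equiv), MgCl2, HEPES–KOH pH 7.5, 30 °C, dark, Ar; MeOH/CHCl3 extraction; silica gel (hexane/acetone) to free diol 7 from 5 and 6
Reagents that add atoms: none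
Why: The elongase, an integral-membrane prenyltransferase of the UbiA type, ionises 4 with bound magnesium ions to the 4-hydroxy-3-methylbut-2-enyl cation, the isolated C1=C2 alkene of a ψ end of 5 attacks C1'' through C2 so that the charge moves to the tertiary C1, and an active-site base removes a proton from the C16 methyl to leave the isopropenyl group; the same sequence at the other end turns 6 into 7. The closest known reaction is this elongation step of bacterial C50 carotenoid biosynthesis, a prenyl transfer to a C=C bond with deprotonation, the same alkylation–deprotonation pattern as the branching prenyl couplings that lead to lavandulyl skeletons. No ring is closed. C2 and C2' are the only new stereocentres and both are set by the enzyme, which holds the end group so that the allyl cation reaches only one face of C1=C2, the face that gives R at each end as in 9. The step needs site selectivity for the two terminal alkenes over the eleven conjugated ones and attack on C1'' in place of C3'' of the donor: the ψ end is the only alkene at the end of a flexible C3–C4 link that gives a non-conjugated tertiary cation flanked by methyl protons and fits the closed end of the substrate channel, and the E geometry of the arm is kept because the C2''=C3'' bond of the donor is never broken.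

Step 4
Reactants: 7 flavuxanthin
Product: 9 (2R,2'R)-2,2'-bis[(2E)-4-hydroxy-3-methylbut-2-enyl]-β,β-carotene (C.p. 450, CNP0359519.1), via half-cyclised diol 8 (not isolated)
Conditions: C50 carotenoid β-cyclase (heterodimer LbtB/LbtC of Dietzia sp.) as membrane fraction of recombinant Escherichia coli, 7 (free of 5 and 6) in phosphatidylcholine liposomes, HEPES–KOH pH 7.5, 30 °C, dark, Ar; MeOH/CHCl3 extraction, chromatography, crystallisation
Reagents that add atoms: none
Why: Enzymatic cation–olefin cyclisation of the carotenoid cyclase type, in which protonation of the isopropenyl CH2 (C16) gives the tertiary C1 cation, C6 of the C5=C6 alkene closes the six-membered ring (6-endo) and loss of H6 places the ring alkene at C5=C6 in conjugation with the polyene, while C2 and C2' are not touched and keep their R configuration and no new stereocentre forms.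

**Compound list**

1 | 2-methyl-2-vinyloxirane (isoprene monoxide, racemic) | C=CC1(C)CO1 | starting material
2 | trichlorotitanium (E)-4-chloro-2-methylbut-2-en-1-olate | Cl[Ti](Cl)(Cl)OC/C(C)=C/CCl | intermediate
3 | (E)-4-chloro-2-methylbut-2-en-1-ol | OC/C(C)=C/CCl | intermediate
4 | (E)-4-hydroxy-3-methylbut-2-en-1-yl diphosphate (HMBPP, drawn as the free acid) | C/C(CO)=C\COP(=O)(O)OP(=O)(O)O | intermediate
5 | all-E-lycopene (ψ,ψ-carotene) | CC(C)=CCC/C(C)=C/C=C/C(C)=C/C=C/C(C)=C/C=C/C=C(C)/C=C/C=C(C)/C=C/C=C(C)/CCC=C(C)C | starting material
6 | nonaflavuxanthin, (2R)-2-[(2E)-4-hydroxy-3-methylbut-2-enyl]-1,16-didehydro-1,2-dihydro-ψ,ψ-carotene | C=C(C)[C@@H](C/C=C(\C)CO)CC/C(C)=C/C=C/C(C)=C/C=C/C(C)=C/C=C/C=C(C)/C=C/C=C(C)/C=C/C=C(C)/CCC=C(C)C | intermediate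
7 | flavuxanthin, (2R,2'R)-2,2'-bis[(2E)-4-hydroxy-3-methylbut-2-enyl]-1,16,1',16'-tetradehydro-1,2,1',2'-tetrahydro-ψ,ψ-carotene | C=C(C)[C@@H](C/C=C(\C)CO)CC/C(C)=C/C=C/C(C)=C/C=C/C(C)=C/C=C/C=C(C)/C=C/C=C(C)/C=C/C=C(C)/CC[C@H](C/C=C(\C)CO)C(C)=C | intermediate
8 | half-cyclised diol, (2R,2'R)-2,2'-bis[(2E)-4-hydroxy-3-methylbut-2-enyl]-1',16'-didehydro-1',2'-dihydro-β,ψ-carotene | C=C(C)[C@@H](C/C=C(\C)CO)CC/C(C)=C/C=C/C(C)=C/C=C/C(C)=C/C=C/C=C(C)/C=C/C=C(C)/C=C/C1=C(C)CC[C@H](C/C=C(\C)CO)C1(C)C | intermediate
9 | (2R,2'R)-2,2'-bis[(2E)-4-hydroxy-3-methylbut-2-enyl]-β,β-carotene (C.p. 450) | CC1=C(/C=C/C(C)=C/C=C/C(C)=C/C=C/C=C(C)/C=C/C=C(C)/C=C/C2=C(C)CC[C@H](C/C=C(\C)CO)C2(C)C)C(C)(C)[C@@H](C/C=C(\C)CO)CC1 | target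

**Step count and risks**

Total step count: 4. Longest linear sequence: 4 steps (1 to 3 to 4 to 7 to 9); lycopene 5 enters in step 3.

The three steps most likely to fail, in order of risk:

Step 3. The hydroxylated donor may be bound or ionised poorly by the cell-free enzyme, and transfer may stall after the first arm because the very lipophilic substrate exchanges slowly between liposome and membrane. The fallback sets out from lycopene 5 and comes back to the route at flavuxanthin 7, and it gives up the cell-free format. Lycopene 5 is formed inside an Escherichia coli strain that carries the genes for geranylgeranyl diphosphate synthase, phytoene synthase and phytoene desaturase together with the elongase gene. The C5 donor is then drawn from the methylerythritol phosphate pathway of the cell, of which 4 is a member. This is the setting in which lycopene elongases are known to deliver 7, so the question of donor and of substrate delivery no longer arises. The cell pellet is extracted with MeOH/acetone and 7 is purified as before. No new compound arises on this way (F0).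

Step 4. After ring closure the C5 cation may lose a proton from C4 or from the C18 methyl in place of C6, or closure may stop after one end, so that ε, γ or half-open end groups result. The fallback sets out from flavuxanthin 7 and comes back at the target 9. Flavuxanthin 7 is cyclised with the well-characterised C50 carotenoid ε-cyclase (decaprenoxanthin synthase, the CrtYe/CrtYf pair of Corynebacterium glutamicum) under the conditions of step 4 to give decaprenoxanthin F1, the (2R,6R,2'R,6'R) ε,ε isomer. The two ε rings are then moved into conjugation by the known base-mediated ε to β isomerisation of carotenoid end groups (KOCH3, DMSO, 80 to 100 °C, Ar, dark). Deprotonation at the doubly allylic C6 and C6' and reprotonation at C4 and C4' erases the C6 stereocentres and leaves C2 and C2' untouched, which gives 9.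

Step 2. The substrate's own hydroxyl may attack the allylic chloride of a second molecule, diphosphate may attack in the SN2' sense, or the chloride may hydrolyse while the displacement is slow. The fallback sets out from chloro alcohol 3 and comes back at HMBPP 4, and it masks the hydroxyl. Acetylation of 3 (Ac2O, pyridine, CH2Cl2, 0 °C) should give (E)-4-chloro-2-methylbut-2-enyl acetate F2. Displacement with (n-Bu4N)3HP2O7 in MeCN should give (E)-4-acetoxy-3-methylbut-2-enyl diphosphate F3. Methanolysis of the acetate (catalytic K2CO3, MeOH, 0 °C to rt), conditions under which allylic diphosphates are stable, followed by the ion exchange of step 2 should give 4.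

Further compounds
F0 | step 3 | none | none
F1 | step 4 | decaprenoxanthin, (2R,6R,2'R,6'R)-2,2'-bis[(2E)-4-hydroxy-3-methylbut-2-enyl]-ε,ε-carotene | CC1=CC[C@H](C/C=C(\C)CO)C(C)(C)[C@@H]1/C=C/C(C)=C/C=C/C(C)=C/C=C/C=C(C)/C=C/C=C(C)/C=C/[C@@H]1C(C)=CC[C@H](C/C=C(\C)CO)C1(C)C
F2 | step 2 | (E)-4-chloro-2-methylbut-2-enyl acetate | CC(=O)OC/C(C)=C/CCl
F3 | step 2 | (E)-4-acetoxy-3-methylbut-2-enyl diphosphate (drawn as the free acid) | CC(=O)OC/C(C)=C/COP(=O)(O)OP(=O)(O)O
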